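**Strategy.** The target is (2S)-5-hydroxy-6,7,3',4'-tetramethoxyflavanone. Ring C is cut at C3–C4 and at O1–C8a, exploiting the 1,3-relationship of the C4 ketone and the oxygen-bearing C2 across the C3 methylene, and the position of O1 on ring A carbon C8a ortho to the acyl carbon. A lithiated 2-aryl-1,3-dithiane (C4 acyl anion, ortho-fluorine at C8a) opens (R)-(3,4-dimethoxyphenyl)oxirane at its CH2; the liberated benzylic alkoxide then displaces fluoride in the same flask, closing ring C. The dithiane, a temporary spiro ring, blocks base-induced retro-oxa-Michael racemisation; its hydrolysis and chelation-controlled 5-O-demethylation finish the route.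

Key step: step 5

Remark: flavanone numbering is used for the target (O1, C2, C3, C4, C4a, C5 to C8, C8a; ring A is the benzo ring, ring B the 3,4-dimethoxyphenyl group, ring C the pyranone); the only stereocentre, C2, is S.

**Step 1**
Reactants: 1 3,4,5-trimethoxyaniline
Product: 3 5-fluoro-1,2,3-trimethoxybenzene, via diazonium tetrafluoroborate 2 (not isolated)
Conditions: NOBF4, CH2Cl2, 0 °C; then 1,2-dichlorobenzene, 110 °C
Reagents that add atoms: nitrosonium tetrafluoroborate, N#[O+].F[B-](F)(F)F
Why: Balz–Schiemann reaction: NO+ diazotises the aniline and the diazonium tetrafluoroborate loses N2 on heating, the aryl cation taking fluoride from BF4−.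

**Step 2**
Reactants: 3 5-fluoro-1,2,3-trimethoxybenzene
Product: 5 6-fluoro-2,3,4-trimethoxybenzaldehyde, via aryllithium 4 (not isolated)
Conditions: n-BuLi, THF, −78 °C; DMF, −78 to 0 °C; H2O
Reagents that add atoms: N,N-dimethylformamide, CN(C)C=O
Why: Directed ortho-metalation: the two equivalent ring C–H positions each lie between F and OMe, the most acidic site, and the aryllithium, stable at −78 °C, is formylated by DMF.

**Step 3**
Reactants: 5 6-fluoro-2,3,4-trimethoxybenzaldehyde
Product: 6 2-(6-fluoro-2,3,4-trimethoxyphenyl)-1,3-dithiane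
Conditions: HS(CH2)3SH, BF3·OEt2, CH2Cl2, 0 °C to rt
Reagents that add atoms: propane-1,3-dithiol, SCCCS
Why: Lewis-acid-catalysed dithioacetalisation of the aldehyde (Corey–Seebach dithiane formation), which installs the temporary ring that masks C4 and reverses its polarity.

**Step 4**
Reactants: 7 2-chloro-1-(3,4-dimethoxyphenyl)ethan-1-one
Product: 9 (R)-2-(3,4-dimethoxyphenyl)oxirane, via (R)-chlorohydrin 8 (not isolated)
Conditions: RuCl(p-cymene)[(S,S)-TsDPEN] (0.5 mol %), HCO2H/Et3N (5:2), EtOAc, rt; then 2 M NaOH, i-PrOH, 0 °C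
Reagents that add atoms: none
Why: Noyori–Ikariya asymmetric transfer hydrogenation of the α-chloro ketone sets the stereocentre by catalyst control (the (S,S)-ligand should give the (R)-chlorohydrin, the same facial sense as for (S)-1-arylethanols, the descriptor changing only through the CH2Cl priority), and intramolecular Williamson closure at the CH2Cl carbon leaves that centre untouched.

**Step 5**
Reactants: 6 2-(6-fluoro-2,3,4-trimethoxyphenyl)-1,3-dithiane; 9 (R)-2-(3,4-dimethoxyphenyl)oxirane
Product: 12 (2S)-2-(3,4-dimethoxyphenyl)-5,6,7-trimethoxyspiro[chromane-4,2'-[1,3]dithiane], via lithiated dithiane 10 (not isolated), via lithium alkoxide 11 (not isolated)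
Conditions: n-BuLi, THF, −78 to −40 °C; 9, DMPU, −78 °C to rt; then KOtBu, 65 °C (one flask)
Reagents that add atoms: none
Why: n-BuLi removes the doubly sulfur-stabilised benzylic proton of 6 to give the acyl-anion equivalent 10, which opens epoxide 9 by SN2 attack at the unsubstituted CH2 (C3–C4 bond) and releases the benzylic alkoxide 11; after exchange to the potassium alkoxide this oxygen adds to the fluorine-bearing carbon of ring A and expels fluoride through a Meisenheimer intermediate (O1–C8a bond). The closest known reaction types are the Corey–Seebach opening of terminal epoxides by 2-aryl-2-lithio-1,3-dithianes and the alkoxide SNAr cyclisation of unactivated ortho-fluoroaryl propanols to chromans, here run in sequence in one flask. Ring C closes in a six-membered exo mode at the ipso carbon (6-exo-trig-type addition–elimination), helped by the gem-disubstituted dithiane carbon. C2 is not a new stereocentre: its C–O bond is never broken, so the configuration of the (R)-epoxide is carried over unchanged (the descriptor becomes S only through the priority change). The step needs terminal over benzylic epoxide opening, secured by the bulk of the tertiary carbanion and by DMPU, which tempers lithium-assisted benzylic ionisation, and fluoride over methoxide displacement at the two ortho carbons, secured by the much higher SNAr reactivity of C–F. Because C4 is a dithioketal and not a carbonyl, neither 11 nor 12 can enter retro-aldol, E1cB or retro-oxa-Michael pathways under the basic conditions.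

**Step 6**
Reactants: 12 (2S)-2-(3,4-dimethoxyphenyl)-5,6,7-trimethoxyspiro[chromane-4,2'-[1,3]dithiane]
Product: 13 (2S)-2-(3,4-dimethoxyphenyl)-5,6,7-trimethoxychroman-4-one
Conditions: MeI, CaCO3, MeCN/H2O (4:1), 45 °C
Reagents that add atoms: water, O
Why: Alkylative dithiane hydrolysis: S-methylation turns sulfur into a leaving group, the thionium ion stabilised by the electron-rich ring is captured by water, and the CaCO3-buffered neutral medium avoids base-induced ring opening of the flavanone, so C2 should be retained.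

**Step 7**
Reactants: 13 (2S)-2-(3,4-dimethoxyphenyl)-5,6,7-trimethoxychroman-4-one
Product: 14 (2S)-2-(3,4-dimethoxyphenyl)-5-hydroxy-6,7-dimethoxychroman-4-one
Conditions: BCl3 (1.5 equiv), CH2Cl2, −78 to 0 °C; then H2O
Reagents that add atoms: none
Why: Chelation-controlled ether cleavage: BCl3 binds the C4 carbonyl and the peri 5-OMe oxygen in a six-membered chelate and chloride removes only that methyl, while the other four methoxy groups and C2 should stay untouched at or below 0 °C.

**Compound list**
1 | 3,4,5-trimethoxyaniline | COc1cc(N)cc(OC)c1OC | starting material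
2 | 3,4,5-trimethoxybenzenediazonium tetrafluoroborate | COc1cc([N+]#N)cc(OC)c1OC.F[B-](F)(F)F | intermediate
3 | 5-fluoro-1,2,3-trimethoxybenzene | COc1cc(F)cc(OC)c1OC | intermediate
4 | (6-fluoro-2,3,4-trimethoxyphenyl)lithium | [Li]c1c(F)cc(OC)c(OC)c1OC | intermediate
5 | 6-fluoro-2,3,4-trimethoxybenzaldehyde | O=Cc1c(F)cc(OC)c(OC)c1OC | intermediate
6 | 2-(6-fluoro-2,3,4-trimethoxyphenyl)-1,3-dithiane | COc1cc(F)c(C2SCCCS2)c(OC)c1OC | intermediate
7 | 2-chloro-1-(3,4-dimethoxyphenyl)ethan-1-one | COc1ccc(C(=O)CCl)cc1OC | starting material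
8 | (R)-2-chloro-1-(3,4-dimethoxyphenyl)ethan-1-ol | COc1ccc([C@@H](O)CCl)cc1OC | intermediate
9 | (R)-2-(3,4-dimethoxyphenyl)oxirane | COc1ccc([C@@H]2CO2)cc1OC | intermediate
10 | [2-(6-fluoro-2,3,4-trimethoxyphenyl)-1,3-dithian-2-yl]lithium | COc1cc(F)c(C2([Li])SCCCS2)c(OC)c1OC | intermediate
11 | lithium (1S)-1-(3,4-dimethoxyphenyl)-2-[2-(6-fluoro-2,3,4-trimethoxyphenyl)-1,3-dithian-2-yl]ethan-1-olate | COc1ccc([C@@H](O[Li])CC2(c3c(F)cc(OC)c(OC)c3OC)SCCCS2)cc1OC | intermediate
12 | (2S)-2-(3,4-dimethoxyphenyl)-5,6,7-trimethoxyspiro[chromane-4,2'-[1,3]dithiane] | COc1ccc([C@@H]2CC3(SCCCS3)c3c(cc(OC)c(OC)c3OC)O2)cc1OC | intermediate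
13 | (2S)-2-(3,4-dimethoxyphenyl)-5,6,7-trimethoxychroman-4-one | COc1ccc([C@@H]2CC(=O)c3c(cc(OC)c(OC)c3OC)O2)cc1OC | intermediate
14 | (2S)-2-(3,4-dimethoxyphenyl)-5-hydroxy-6,7-dimethoxychroman-4-one | COc1ccc([C@@H]2CC(=O)c3c(cc(OC)c(OC)c3O)O2)cc1OC | target

**Total step count:** 7. **Longest linear sequence:** 6 steps (steps 1, 2, 3, 5, 6, 7); the epoxide branch is step 4.

**Steps most likely to fail**

Step 5. The deprotonation may go kinetically to the ring position between F and OMe, with aryne-type decomposition on warming. The electron-rich epoxide may open at the benzylic carbon or rearrange under lithium assistance. The alkoxide may fail to displace fluoride from the electron-rich ring. The fallback replaces the fluoride displacement by a Mitsunobu closure that forms O1–C2 with inversion, so no fluoroarene and no SNAr are needed. It sets out from 7, which is reduced with the enantiomeric catalyst RuCl(p-cymene)[(R,R)-TsDPEN] in HCO2H/Et3N to (S)-2-chloro-1-(3,4-dimethoxyphenyl)ethan-1-ol F1 and closed in the same flask with NaOH to (S)-2-(3,4-dimethoxyphenyl)oxirane F2. Purchased 3,4,5-trimethoxyphenol F3 is ortho-formylated (MgCl2, Et3N, paraformaldehyde, MeCN, reflux) to 6-hydroxy-2,3,4-trimethoxybenzaldehyde F4. This is converted with propane-1,3-dithiol and BF3·OEt2 into 2-(1,3-dithian-2-yl)-3,4,5-trimethoxyphenol F5. Its dianion (n-BuLi, 2.1 equiv, THF) should open F2 at the CH2 to give 2-{2-[(2R)-2-(3,4-dimethoxyphenyl)-2-hydroxyethyl]-1,3-dithian-2-yl}-3,4,5-trimethoxyphenol F6. PPh3 and DIAD in THF at 0 °C should then close the ring with inversion at the carbinol carbon. The fallback comes back to the route at 12.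

Step 7. The Lewis acid may ionise the para-methoxybenzylic C2–O1 bond or open ring C to the chalcone, which would erode the enantiomeric purity, and a second methyl (at O6) may be lost. The fallback carries the C5 oxygen as a benzyl ether from the aldehyde stage and ends with a neutral hydrogenolysis. It sets out from 5, whose methoxy group ortho to the formyl group is cleaved with BCl3 (CH2Cl2, −78 to 0 °C) to 6-fluoro-2-hydroxy-3,4-dimethoxybenzaldehyde F7. The dithiane is made before benzylation, because BF3/thiol mixtures cleave benzyl ethers, giving 2-(1,3-dithian-2-yl)-3-fluoro-5,6-dimethoxyphenol F8. Benzylation (BnBr, K2CO3, DMF) gives 2-[2-(benzyloxy)-6-fluoro-3,4-dimethoxyphenyl]-1,3-dithiane F9. Under the conditions of step 5 with 9 this should give (2S)-5-(benzyloxy)-2-(3,4-dimethoxyphenyl)-6,7-dimethoxyspiro[chromane-4,2'-[1,3]dithiane] F10. The conditions of step 6 should give (2S)-5-(benzyloxy)-2-(3,4-dimethoxyphenyl)-6,7-dimethoxychroman-4-one F11. H2 over Pd/C in EtOAc at rt removes the benzyl group, and the fallback comes back to the route at 14.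

Step 6. S-Methylation of the hindered spiro dithioketal may be too slow, and more forcing electrophilic or oxidising reagents may attack the electron-rich rings. The fallback is a two-stage oxidative unmasking through an isolated S-oxide. It sets out from 12, which is oxidised with mCPBA (1.0 equiv, CH2Cl2, −78 °C) to (2S)-2-(3,4-dimethoxyphenyl)-5,6,7-trimethoxyspiro[chromane-4,2'-[1,3]dithiane] 1'-oxide F12, a mixture of sulfoxide diastereomers. The activated thioacetal S-oxide is then hydrolysed with dilute aqueous HCl in THF at rt, and the fallback comes back to the route at 13.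

**Further compounds**
F1 | step 5 | (S)-2-chloro-1-(3,4-dimethoxyphenyl)ethan-1-ol | COc1ccc([C@H](O)CCl)cc1OC
F2 | step 5 | (S)-2-(3,4-dimethoxyphenyl)oxirane | COc1ccc([C@H]2CO2)cc1OC
F3 | step 5 | 3,4,5-trimethoxyphenol (purchased) | COc1cc(O)cc(OC)c1OC
F4 | step 5 | 6-hydroxy-2,3,4-trimethoxybenzaldehyde | O=Cc1c(O)cc(OC)c(OC)c1OC
F5 | step 5 | 2-(1,3-dithian-2-yl)-3,4,5-trimethoxyphenol | COc1cc(O)c(C2SCCCS2)c(OC)c1OC
F6 | step 5 | 2-{2-[(2R)-2-(3,4-dimethoxyphenyl)-2-hydroxyethyl]-1,3-dithian-2-yl}-3,4,5-trimethoxyphenol | COc1ccc([C@H](O)CC2(c3c(O)cc(OC)c(OC)c3OC)SCCCS2)cc1OC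
F7 | step 7 | 6-fluoro-2-hydroxy-3,4-dimethoxybenzaldehyde | O=Cc1c(F)cc(OC)c(OC)c1O
F8 | step 7 | 2-(1,3-dithian-2-yl)-3-fluoro-5,6-dimethoxyphenol | COc1cc(F)c(C2SCCCS2)c(O)c1OC
F9 | step 7 | 2-[2-(benzyloxy)-6-fluoro-3,4-dimethoxyphenyl]-1,3-dithiane | COc1cc(F)c(C2SCCCS2)c(OCc2ccccc2)c1OC
F10 | step 7 | (2S)-5-(benzyloxy)-2-(3,4-dimethoxyphenyl)-6,7-dimethoxyspiro[chromane-4,2'-[1,3]dithiane] | COc1ccc([C@@H]2CC3(SCCCS3)c3c(cc(OC)c(OC)c3OCc3ccccc3)O2)cc1OC
F11 | step 7 | (2S)-5-(benzyloxy)-2-(3,4-dimethoxyphenyl)-6,7-dimethoxychroman-4-one | COc1ccc([C@@H]2CC(=O)c3c(cc(OC)c(OC)c3OCc3ccccc3)O2)cc1OC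
F12 | step 6 | (2S)-2-(3,4-dimethoxyphenyl)-5,6,7-trimethoxyspiro[chromane-4,2'-[1,3]dithiane] 1'-oxide (sulfoxide diastereomers) | COc1ccc([C@@H]2CC3(SCCCS3=O)c3c(cc(OC)c(OC)c3OC)O2)cc1OC
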